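I began with a subtraction: in the earlier runs, substrate not read as substrate, target or side product B must stand as open intermediate, so that intermediate can be counted. Partner A, in the flasks asked about the smallest charge, has one way in: it becomes second intermediate, which then goes to target, side product B or side product A. Between target and side product B, I took the choice to follow the ratio r = c(open intermediate)/c(substrate).

| flask | substrate | partner A | partner B | remark | time |
|---|---|---|---|---|---|
| violet | 0.10 M | 0.095 M | 0.15 M | run made earlier |  |
| green | 0.10 M | 0.095 M | 0.075 M | run made earlier |  |
| amber | 0.10 M | 0.095 M | 0.30 M | run made earlier |  |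
| epsilon | 0.10 M | 0.0950 M | 0.150 M | one stirred flow tank at steady state, fed with the mixture as stated, mean residence time 4.0 h |  |
| beta | 0.10 M | 0.0950 M (fed, over 4.00 h) | 0.150 M | a stirred flask in which partner A is dosed at a steady rate over 4.00 h without added volume, worked up at 4.0 h | 4.0 h |
| eta | 0.10 M (fed, over 4.00 h) | 0.0950 M | 0.150 M | a stirred flask in which substrate is dosed at a steady rate over 4.00 h without added volume, worked up at 4.0 h | 4.0 h |
| zeta | 0.10 M | 0.0950 M | 0.150 M | everything together in a closed stirred flask, run for 4.0 h | 4.0 h |

| run | time / h | target / % | side product B / % | substrate / % |
|---|---|---|---|---|
| violet | 0.667 | 2.0 | 10.7 | 67.5 |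
| violet | 1.33 | 5.6 | 19.1 | 51.5 |
| violet | 2.00 | 8.1 | 24.6 | 42.7 |
| violet | 2.50 | 8.8 | 25.9 | 37.8 |
| green | 0.667 | 0.7 | 8.0 | 82.6 |
| green | 1.33 | 1.7 | 14.2 | 72.4 |
| green | 2.00 | 2.4 | 18.7 | 67.5 |
| green | 2.50 | 3.3 | 20.9 | 64.5 |
| amber | 0.667 | 4.8 | 12.5 | 45.2 |
| amber | 1.33 | 11.5 | 18.0 | 24.4 |
| amber | 2.00 | 15.6 | 19.4 | 14.8 |
| amber | 2.50 | 18.3 | 20.3 | 10.7 |

(readings scatter by 0.3 percentage points)

- the stated concentrations are those of everything mixed, before any reaction; amounts are the same in each set-up
- reactions considered so far: partner B + partner A -> second intermediate; second intermediate -> side product A; substrate + second intermediate -> side product B; substrate + partner B -> open intermediate; open intermediate + second intermediate -> target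
- the feed brings no volume worth counting
- the earlier runs were made in a closed, stirred flask

- the set-up with the highest share of target in all that became target or side product B, at the outlet or at the end ("none" if the first two lie within 2 percentage points) (epsilon / beta / eta / zeta / none)
- share of target in all that became target or side product B, at the outlet or at the end, epsilon
- share of target in all that became target or side product B, at the outlet or at the end, beta
- share of target in all that became target or side product B, at the outlet or at the end, eta
- share of target in all that became target or side product B, at the outlet or at the end, zeta

From 1.33 h to 2.50 h in the amber run, target gained 2.96 times what side product B gained, while r, taken as the mean of open intermediate at those two readings over the mean of substrate, was 2.76. The selectivity factor s, target made per side product B made when open intermediate and substrate stand equal, is the quotient of the two, 1.07. It is a reading, resting on a side product B gain of 2.3 percentage points. The share of target at any instant is then s·r/(1+s·r), with break-even at r = 0.933.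

Now the violet run in slow motion. In the first instants r is zero, so second intermediate meeting substrate gives side product B, and at 0.667 h side product B stood at 10.7% against 2.0% target, with r at 0.293. By 2.00 h r had reached 0.576. At 2.50 h it was 0.728, still short of break-even, and the share so far was 25.4%. Since r climbed, I expected dosing partner A to place second intermediate later, at higher r, and I put beta first and zeta, the violet charge run to 4.0 h, above that violet share.

The forecast gave 43% for epsilon, 54% for beta, 27% for eta and 30% for zeta, and chose beta, reasoning that “A arrives after open intermediate has built up”.

The flasks gave 34.5% for epsilon, below the forecast's low end of 36%, 58.0% for beta, 19.5% for eta and 28.4% for zeta, so beta came first.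

    partner B + partner A → second intermediate (k = 0.430 L mol⁻¹ min⁻¹)
    second intermediate → side product A (k = 0.00760 min⁻¹)
    substrate + second intermediate → side product B (k = 0.0850 L mol⁻¹ min⁻¹)
    substrate + partner B → open intermediate (k = 0.0740 L mol⁻¹ min⁻¹)
    open intermediate + second intermediate → target (k = 0.0870 L mol⁻¹ min⁻¹)

Turned round, the rule reads a share as an effective r: 1.29 in beta, above break-even, and 0.371 in zeta, below it. The neighbour of zeta charged with 0.038 M of partner A ended at r = 2.45, where the rule gives 72.4% for the last instants, but its accumulated share was 37.8%, an effective r of 0.568.

The earlier runs and the new flask were computed with constants of no real substance; the scatter is artificial.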